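If we count what is left and not what is made, our reckoning needs one straight line for each temperature a flask stands at.

| flask | D | J | temperature | remark | time |
|---|---|---|---|---|---|
| maple | 0.0074 M | 0.22 mM | 30 °C | run made earlier |  |
| ash | 0.017 M | 0.22 mM | 41 °C | run made earlier |  |
| summer | 0.011 M | 0.220 mM |  | at 45 °C until 2.0 d, from then on at 25 °C | 3.0 d |
| noon | 0.011 M | 0.220 mM | 45 °C |  | 3.0 d |
| winter | 0.011 M | 0.220 mM | 25 °C |  | 3.0 d |

- maple (time / d: J / %, Z / %): 1.25: 98.5, 4.3; 2.50: 94.3, 8.1; 4.00: 90.4, 12.6; 5.00: 87.3, 16.1; 6.00: 84.2, 18.2; 8.00: 78.3, 25.1
- ash (time / d: J / %, Z / %): 0.250: 98.1, 3.5; 0.625: 96.0, 5.6; 1.25: 92.5, 8.4; 2.08: 89.0, 12.3; 3.00: 85.0, 16.2; 4.00: 80.4, 21.2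

(each reading ± 0.3 percentage points)

- amounts and yields of J count E too
- given per volume of solution although it is solid: E
- the earlier runs were read with a standard deviation of 0.3 percentage points
- steps thought possible: E <-> J; D -> J; D + J -> 2 J; J -> Z

- which flask leads in share of J in all that became J or Z ("all alike" within 1.5 percentage points) (summer / noon / winter / all alike)
- share of J in all that became J or Z, summer
- share of J in all that became J or Z, noon
- share of J in all that became J or Z, winter

We read the maple run row by row. J + Z is 103% at the first reading and 103% at the last, close to the charge of D and J together. So D has already become J at the first reading, and the total holds. In our flasks that total is 11.2 mM, and the asked share is the fraction of it that is not yet Z.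

Now the Z column. In maple, Z gains 0.223 mM/d in the earlier rows and 0.231 mM/d in the later ones, while J falls from 98.5% to 78.3%. That is a line, not a decay. We take it that E keeps dissolved [J] steady.

From first to last reading, the slope is 0.228 mM/d in maple and 0.802 mM/d in ash. We assume it ignores the charge of D. Carrying the logarithm of the slope on in proportion to the degrees gives 1.27 mM/d at 45 °C and 0.129 mM/d at 25 °C. We call this the drain, the zero-order rate of Z while E stands.

Our fractions left are 76.3% for summer, 66.1% for noon and 96.6% for winter. They run high, since the ash line starts 0.394 mM above zero at its first reading and we add no such head start.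

The forecast names winter, with 74% for summer, 65% for noon and 96.3% for winter, and it adds a burst “from supersaturation before crystallising”, so its noon stands lower than ours.

The flasks give 73.8% for summer, 64.2% for noon and 96.4% for winter, so winter leads.

    E ⇌ J, rate k1*(cs1 - [J]) while solid is left; crystals form when [J] > cs1 (solubility = 0.170 mM, k = 0.126 /min)
    D → J (k = 3.03 × 10⁻⁶ /min, Ea = 109 kJ/mol)
    D + J → 2 J (k = 73.9 /M/min, Ea = 53.0 kJ/mol)
    J → Z (k = 4.93 × 10⁻⁴ /min, Ea = 92.0 kJ/mol)
    (constants at 25 °C)

In noon, D + J → 2 J has 100% of its turnover behind it by 0.300 d, and half of the crystallising is done by 0.0733 h. J → Z then runs while E stands, still 64.0% at 3.00 d. Between 1.50 d and 3.00 d, noon's Z rises at 1.20 mM/d, beside our drain of 1.27 mM/d. At 1.50 d it already stands 0.321 mM above the drain line.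

Now noon read at 12.0 d. The drain empties the total in 8.82 d, earlier than that reading, so we expect no J. The computed share there is 0%, with Z at 102% of the D charged.

(The data were generated by integration on assumed constants; noise was put on by code.)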